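**Plan**
The target is an achiral flavonol, so after removing four protecting groups the retrosynthesis cuts ring A at C5–C6, C7–C8 and C4a–C5, with C8–C8a traced to a 1,2-shift.
This is possible because ring C is a 2-aryl-3-oxygenated 4-pyranone (the kojic acid pattern) whose C4a=C8a double bond can act as the alkene of a dienylketene.
Ring A carries 5-OH, 6-Me, 7-O and 8-Me in exactly the order delivered by a ketene carbonyl carbon, the two carbons of 1-siloxypropyne and a methyl-bearing ketene carbon.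
Further cuts are C2–C1' (cross-coupling of a ring B boronate) and the acyl carbon on C8a, which goes back to the CH2OH of kojic acid.
Forward: ring C comes from kojic acid, ring B is attached, the side chain becomes a 2-diazopropanoyl group, ring A is closed last by photochemical benzannulation, then deprotection.
No stereocentre has to be set; the only stereogenic atoms (in the cyclobutenone and cyclohexadienone intermediates) are racemic and vanish on aromatisation.

Key step: step 9

Remarks: Ar = 4-methoxy-3,5-bis(triisopropylsilyloxy)phenyl and TIPS = triisopropylsilyl. Pyranone locants follow kojic acid up to compound 14 (kojic C6, C5, C4, C3, C2 become flavone C2, C3, C4, C4a, C8a). Diazoethane is assumed to be used as a freshly prepared, dried ethereal solution, which is a reagent preparation and not a step.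

**Route**

Step 1
Reactants: 1 2-methoxyresorcinol
Product: 2 2-methoxy-1,3-bis(triisopropylsilyloxy)benzene
Conditions: TIPSCl (2.4 equiv), imidazole (5 equiv), DMF, 40 °C
Reagents that add atoms: triisopropylsilyl chloride, CC(C)[Si](Cl)(C(C)C)C(C)C
Why: Silylation of both phenols with a silyl chloride and imidazole should be straightforward, and aryl TIPS ethers are chosen because they should survive the aqueous base of step 6 and the oxidant of step 7 and leave together with the C7 silyl ether in step 10.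

Step 2
Reactants: 2 2-methoxy-1,3-bis(triisopropylsilyloxy)benzene
Product: 3 2-Ar-4,4,5,5-tetramethyl-1,3,2-dioxaborolane
Conditions: [Ir(OMe)(cod)]2 (1.5 mol%), 4,4'-di-tert-butyl-2,2'-bipyridine (3 mol%), B2pin2 (1.0 equiv), THF, 70 °C
Reagents that add atoms: bis(pinacolato)diboron, CC1(C)OB(OC1(C)C)B1OC(C)(C)C(C)(C)O1
Why: Aromatic C–H borylation with [Ir(OMe)(cod)]2 and a bipyridine ligand is sterically controlled, and C5 is the only ring C–H with no ortho substituent, so the boryl group should enter there alone.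

Step 3
Reactants: 4 propyne
Product: 7 triisopropyl(prop-1-yn-1-yloxy)silane, via propynyllithium 5 (not isolated), via lithium propynolate 6 (not isolated)
Conditions: n-BuLi, THF, −78 °C; then t-BuOOLi (from t-BuOOH and LiN(SiMe3)2), −78 → 0 °C; then TIPSOTf, −78 → 0 °C
Reagents that add atoms: tert-butyl hydroperoxide (its oxygen atom), CC(C)(C)OO; triisopropylsilyl trifluoromethanesulfonate, CC(C)[Si](OS(=O)(=O)C(F)(F)F)(C(C)C)C(C)C
Why: Oxidation of a lithium acetylide by lithium tert-butyl peroxide to the ynolate followed by O-silylation with a bulky silyl triflate (Julia-type siloxyalkyne synthesis) is an established one-flask route to triisopropylsiloxyalkynes.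

Step 4
Reactants: 8 kojic acid
Product: 9 6-bromo-5-hydroxy-2-(hydroxymethyl)-4H-pyran-4-one
Conditions: NBS (1.05 equiv), MeCN/H2O, 0 °C → rt
Reagents that add atoms: N-bromosuccinimide, BrN1C(=O)CCC1=O
Why: Electrophilic bromination should occur at C6, ortho to the enolic 5-OH, the position at which kojic acid reacts with electrophiles (as in its Mannich and aldol reactions), while C3 is deactivated.

Step 5
Reactants: 9 6-bromo-5-hydroxy-2-(hydroxymethyl)-4H-pyran-4-one
Product: 10 5-(benzyloxy)-6-bromo-2-(hydroxymethyl)-4H-pyran-4-one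
Conditions: BnBr (1.1 equiv), K2CO3 (1.1 equiv), DMF, rt
Reagents that add atoms: benzyl bromide, BrCc1ccccc1
Why: Williamson etherification is selective because K2CO3 deprotonates only the acidic enolic hydroxyl and leaves the primary alcohol, as in the standard benzylation of kojic acid.

Step 6
Reactants: 10 5-(benzyloxy)-6-bromo-2-(hydroxymethyl)-4H-pyran-4-one; 3 2-Ar-4,4,5,5-tetramethyl-1,3,2-dioxaborolane
Product: 11 5-(benzyloxy)-2-(hydroxymethyl)-6-Ar-4H-pyran-4-one
Conditions: Pd(dppf)Cl2 (5 mol%), K3PO4 (2 equiv), 1,4-dioxane/H2O (10:1), 80 °C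
Reagents that add atoms: none
Why: Suzuki–Miyaura coupling should proceed readily because the C–Br bond of a 2-bromo-4-pyranone is a vinylogous acyl bromide that adds oxidatively with ease, the boronate has no ortho substituent, and the mild phosphate base spares the pyranone ring and the aryl silyl ethers.

Step 7
Reactants: 11 5-(benzyloxy)-2-(hydroxymethyl)-6-Ar-4H-pyran-4-one
Product: 13 5-(benzyloxy)-6-Ar-4-oxo-4H-pyran-2-carboxylic acid, via pyranone aldehyde 12 (not isolated)
Conditions: TEMPO (0.2 equiv), PhI(OAc)2 (2.2 equiv), MeCN/H2O (1:1), rt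
Reagents that add atoms: water, O
Why: Oxoammonium oxidation with TEMPO and PhI(OAc)2 in aqueous acetonitrile takes a primary alcohol through the aldehyde hydrate to the acid under near-neutral conditions that silyl ethers, the benzyl ether and the fully O-protected arene should tolerate.

Step 8
Reactants: 13 5-(benzyloxy)-6-Ar-4-oxo-4H-pyran-2-carboxylic acid
Product: 15 3-(benzyloxy)-6-(2-diazopropanoyl)-2-Ar-4H-pyran-4-one, via pyranone acid chloride 14 (not isolated)
Conditions: 1-chloro-N,N,2-trimethylprop-1-en-1-amine (1.2 equiv), CH2Cl2, 0 °C → rt; then CH3CHN2 (3 equiv), Et2O, −20 → 0 °C; AcOH quench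
Reagents that add atoms: diazoethane, CC=[N+]=[N-] (the chloroenamine, CC(C)=C(Cl)N(C)C, supplies only the chlorine of 14)
Why: Acylation of a diazoalkane by an acid chloride (the first stage of an Arndt–Eistert sequence) should give the α-methyl diazo ketone, with the chloride made under neutral conditions by the Ghosez reagent and the second equivalent of diazoethane taking up the HCl.

Step 9
Reactants: 15 3-(benzyloxy)-6-(2-diazopropanoyl)-2-Ar-4H-pyran-4-one; 7 triisopropyl(prop-1-yn-1-yloxy)silane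
Product: 20 3-(benzyloxy)-5-hydroxy-2-Ar-6,8-dimethyl-7-(triisopropylsilyloxy)-4H-chromen-4-one, via pyranonyl(methyl)ketene 16 (not isolated), via cyclobutenone 17 (not isolated), via dienylketene 18 (not isolated), via cyclohexadienone 19 (not isolated)
Conditions: 7 (2 equiv), degassed ClCH2CH2Cl (0.05 M), hν (440 nm LEDs), 20 °C until 15 is consumed; then 80 °C
Reagents that add atoms: none
Why: Excitation of the long-wavelength n→π* band of the diazo ketone expels N2 and the pyranonyl group migrates to the carbene carbon (Wolff rearrangement) to give ketene 16; blue light is chosen because neither the 3-benzyloxy-4-pyranone nor the 3-benzyloxyflavone product absorbs there, so their own UV photochemistry (hydrogen abstraction from the OCH2 group, pyranone rearrangement) should be avoided. Ketene 16 adds the electron-rich ynol ether 7 by [2+2] cycloaddition to cyclobutenone 17, which on warming opens reversibly by conrotatory four-electron electrocyclic ring opening to dienylketene 18. Ring A then closes by thermal disrotatory six-electron electrocyclisation of the ketene carbon onto C4a, and enolisation of cyclohexadienone 19 gives the hydrogen-bonded C5 phenol without any oxidant. The closest known reaction type is the Danheiser benzannulation in its photochemical Wolff variant, in which alkenyl, aryl and heteroaryl diazo ketones are combined with trialkylsiloxyalkynes; the weakly aromatic pyranone C=C takes the part of the alkene here and should close more easily than a benzene ring. No stereocentre remains, since the quaternary carbon of 17 and the sp3 carbon of 19 are racemic and transient. The step needs the ketene carbonyl carbon to bond to the methyl-bearing alkyne carbon, which the polarisation of the siloxyalkyne (nucleophilic β-carbon) secures, and closure can only occur at C4a because the other neighbour of C8a is the ring oxygen, while reversible ring opening feeds the non-closing dienylketene isomer back through 17.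

Step 10
Reactants: 20 3-(benzyloxy)-5-hydroxy-2-Ar-6,8-dimethyl-7-(triisopropylsilyloxy)-4H-chromen-4-one
Product: 21 3-(benzyloxy)-2-(3,5-dihydroxy-4-methoxyphenyl)-5,7-dihydroxy-6,8-dimethyl-4H-chromen-4-one
Conditions: Bu4NF (3.5 equiv), AcOH (3.5 equiv), THF, 0 °C → rt
Reagents that add atoms: none
Why: Fluoride cleaves all three aryl silyl ethers through the strong Si–F bond, and the acetic acid buffer keeps the liberated phenols protonated so that the benzyl ether, the methyl ether and the chromone are untouched.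

Step 11
Reactants: 21 3-(benzyloxy)-2-(3,5-dihydroxy-4-methoxyphenyl)-5,7-dihydroxy-6,8-dimethyl-4H-chromen-4-one
Product: 22 6,8-di-C-methylmyricetin 4'-methyl ether
Conditions: H2 (1 atm), 10% Pd/C, EtOAc/MeOH, rt
Reagents that add atoms: none
Why: Hydrogenolysis of the 3-O-benzyl ether over Pd/C is the standard release of a flavonol 3-OH, and the tetrasubstituted C2=C3 bond and the aryl methyl ether should not be reduced.

**Compound list**
1 | 2-methoxyresorcinol (2-methoxybenzene-1,3-diol) | COc1c(O)cccc1O | starting material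
2 | 2-methoxy-1,3-bis(triisopropylsilyloxy)benzene | COc1c(O[Si](C(C)C)(C(C)C)C(C)C)cccc1O[Si](C(C)C)(C(C)C)C(C)C | intermediate
3 | 2-[4-methoxy-3,5-bis(triisopropylsilyloxy)phenyl]-4,4,5,5-tetramethyl-1,3,2-dioxaborolane | COc1c(O[Si](C(C)C)(C(C)C)C(C)C)cc(B2OC(C)(C)C(C)(C)O2)cc1O[Si](C(C)C)(C(C)C)C(C)C | intermediate
4 | propyne | CC#C | starting material
5 | prop-1-yn-1-yllithium | CC#C[Li] | intermediate
6 | lithium prop-1-yn-1-olate | CC#CO[Li] | intermediate
7 | triisopropyl(prop-1-yn-1-yloxy)silane | CC#CO[Si](C(C)C)(C(C)C)C(C)C | intermediate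
8 | kojic acid (5-hydroxy-2-(hydroxymethyl)-4H-pyran-4-one) | OCc1cc(=O)c(O)co1 | starting material
9 | 6-bromo-5-hydroxy-2-(hydroxymethyl)-4H-pyran-4-one | OCc1cc(=O)c(O)c(Br)o1 | intermediate
10 | 5-(benzyloxy)-6-bromo-2-(hydroxymethyl)-4H-pyran-4-one | OCc1cc(=O)c(OCc2ccccc2)c(Br)o1 | intermediate
11 | 5-(benzyloxy)-2-(hydroxymethyl)-6-[4-methoxy-3,5-bis(triisopropylsilyloxy)phenyl]-4H-pyran-4-one | OCc1cc(=O)c(OCc2ccccc2)c(-c2cc(O[Si](C(C)C)(C(C)C)C(C)C)c(OC)c(O[Si](C(C)C)(C(C)C)C(C)C)c2)o1 | intermediate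
12 | 5-(benzyloxy)-6-[4-methoxy-3,5-bis(triisopropylsilyloxy)phenyl]-4-oxo-4H-pyran-2-carbaldehyde | O=Cc1cc(=O)c(OCc2ccccc2)c(-c2cc(O[Si](C(C)C)(C(C)C)C(C)C)c(OC)c(O[Si](C(C)C)(C(C)C)C(C)C)c2)o1 | intermediate
13 | 5-(benzyloxy)-6-[4-methoxy-3,5-bis(triisopropylsilyloxy)phenyl]-4-oxo-4H-pyran-2-carboxylic acid | OC(=O)c1cc(=O)c(OCc2ccccc2)c(-c2cc(O[Si](C(C)C)(C(C)C)C(C)C)c(OC)c(O[Si](C(C)C)(C(C)C)C(C)C)c2)o1 | intermediate
14 | 5-(benzyloxy)-6-[4-methoxy-3,5-bis(triisopropylsilyloxy)phenyl]-4-oxo-4H-pyran-2-carbonyl chloride | ClC(=O)c1cc(=O)c(OCc2ccccc2)c(-c2cc(O[Si](C(C)C)(C(C)C)C(C)C)c(OC)c(O[Si](C(C)C)(C(C)C)C(C)C)c2)o1 | intermediate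
15 | 3-(benzyloxy)-6-(2-diazopropanoyl)-2-[4-methoxy-3,5-bis(triisopropylsilyloxy)phenyl]-4H-pyran-4-one | CC(=[N+]=[N-])C(=O)c1cc(=O)c(OCc2ccccc2)c(-c2cc(O[Si](C(C)C)(C(C)C)C(C)C)c(OC)c(O[Si](C(C)C)(C(C)C)C(C)C)c2)o1 | intermediate
16 | 2-{5-(benzyloxy)-6-[4-methoxy-3,5-bis(triisopropylsilyloxy)phenyl]-4-oxo-4H-pyran-2-yl}prop-1-en-1-one (pyranonyl(methyl)ketene) | CC(=C=O)c1cc(=O)c(OCc2ccccc2)c(-c2cc(O[Si](C(C)C)(C(C)C)C(C)C)c(OC)c(O[Si](C(C)C)(C(C)C)C(C)C)c2)o1 | intermediate
17 | 4-{5-(benzyloxy)-6-[4-methoxy-3,5-bis(triisopropylsilyloxy)phenyl]-4-oxo-4H-pyran-2-yl}-2,4-dimethyl-3-(triisopropylsilyloxy)cyclobut-2-en-1-one (racemic) | CC1=C(O[Si](C(C)C)(C(C)C)C(C)C)C(C)(c2cc(=O)c(OCc3ccccc3)c(-c3cc(O[Si](C(C)C)(C(C)C)C(C)C)c(OC)c(O[Si](C(C)C)(C(C)C)C(C)C)c3)o2)C1=O | intermediate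
18 | (3E)-4-{5-(benzyloxy)-6-[4-methoxy-3,5-bis(triisopropylsilyloxy)phenyl]-4-oxo-4H-pyran-2-yl}-2-methyl-3-(triisopropylsilyloxy)penta-1,3-dien-1-one (pyranone cis to the ketene carbon) | O=C=C(C)/C(O[Si](C(C)C)(C(C)C)C(C)C)=C(/C)c1cc(=O)c(OCc2ccccc2)c(-c2cc(O[Si](C(C)C)(C(C)C)C(C)C)c(OC)c(O[Si](C(C)C)(C(C)C)C(C)C)c2)o1 | intermediate
19 | 3-(benzyloxy)-2-[4-methoxy-3,5-bis(triisopropylsilyloxy)phenyl]-6,8-dimethyl-7-(triisopropylsilyloxy)-4aH-chromene-4,5-dione (racemic keto tautomer) | CC1=C(O[Si](C(C)C)(C(C)C)C(C)C)C(C)=C2OC(-c3cc(O[Si](C(C)C)(C(C)C)C(C)C)c(OC)c(O[Si](C(C)C)(C(C)C)C(C)C)c3)=C(OCc3ccccc3)C(=O)C2C1=O | intermediate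
20 | 3-(benzyloxy)-5-hydroxy-2-[4-methoxy-3,5-bis(triisopropylsilyloxy)phenyl]-6,8-dimethyl-7-(triisopropylsilyloxy)-4H-chromen-4-one | Cc1c(O[Si](C(C)C)(C(C)C)C(C)C)c(C)c2oc(-c3cc(O[Si](C(C)C)(C(C)C)C(C)C)c(OC)c(O[Si](C(C)C)(C(C)C)C(C)C)c3)c(OCc3ccccc3)c(=O)c2c1O | intermediate
21 | 3-(benzyloxy)-2-(3,5-dihydroxy-4-methoxyphenyl)-5,7-dihydroxy-6,8-dimethyl-4H-chromen-4-one | Cc1c(O)c(C)c2oc(-c3cc(O)c(OC)c(O)c3)c(OCc3ccccc3)c(=O)c2c1O | intermediate
22 | 6,8-di-C-methylmyricetin 4'-methyl ether (2-(3,5-dihydroxy-4-methoxyphenyl)-3,5,7-trihydroxy-6,8-dimethyl-4H-chromen-4-one) | COc1c(O)cc(-c2oc3c(C)c(O)c(C)c(O)c3c(=O)c2O)cc1O | target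

**Step count**
Total step count: 11.
Longest linear sequence: 8 steps (kojic acid 8 to target 22, steps 4–11). The ring B branch (steps 1–2) joins at step 6 and the siloxyalkyne (step 3) joins at step 9.

**Steps most likely to fail**

Step 9. The excited α-methyl diazo ketone may undergo a 1,2-hydrogen shift from the methyl group to a vinyl ketone instead of rearranging. The fully substituted ketene may also add the ynol ether too slowly, so that dimerisation competes, or the cyclobutenone may stall before closing onto the pyranone. The fallback moves the C8 methyl group to a later stage and uses the best-precedented, unsubstituted form of the annulation. It sets out from acid chloride 14 and returns at 20.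
- Me3SiCHN2 (MeCN/THF, 0 °C) should give 3-(benzyloxy)-6-(2-diazoacetyl)-2-Ar-4H-pyran-4-one F1.
- Irradiation of F1 with 7 under the conditions of step 9 should pass through the monosubstituted pyranonylketene F2, the 4-pyranonyl-2-methyl-3-(triisopropylsilyloxy)cyclobut-2-en-1-one F3, the corresponding dienylketene F4 and the 4aH-chromene-4,5-dione F5 to 3-(benzyloxy)-5-hydroxy-2-Ar-6-methyl-7-(triisopropylsilyloxy)-4H-chromen-4-one F6.
- NIS (DMF, rt) should iodinate the only free ring A position, para to the 5-OH, to give the 8-iodo flavone F7.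
- Suzuki–Miyaura methylation with trimethylboroxine (Pd(dppf)Cl2, K2CO3, dioxane, 90 °C) should then give 20.

Step 8. Diazoethane may add as a 1,3-dipole to the pyranone C=C bond that carries the acyl group (pyrazoline formation), and residual HCl may convert the diazo ketone into an α-chloro ketone. The fallback avoids a free diazoalkane by diazo transfer. It sets out from acid chloride 14 (from 13) and returns at 15.
- MeNH(OMe)·HCl and pyridine should give the N-methoxy-N-methylamide F8.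
- EtMgBr (THF, −78 °C) should give 5-(benzyloxy)-2-propanoyl-6-Ar-4H-pyran-4-one F9.
- Trifluoroacetylation of its enolate (LiN(SiMe3)2, CF3CO2CH2CF3, THF, −78 °C) should give the α-trifluoroacetyl ketone F10.
- Detrifluoroacetylative diazo transfer (MsN3, Et3N, H2O, MeCN) should then give 15.

Step 6. Aqueous base may attack the vinylogous acyl bromide by addition–elimination or open the pyranone ring, and protodeboronation or partial loss of the aryl silyl ethers may accompany the coupling. The fallback is a base-free Stille coupling. It sets out from boronate 3 and returns at 11.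
- Iododeboronation (NaI, TsN(Cl)Na, aqueous THF, rt) should give 5-iodo-2-methoxy-1,3-bis(triisopropylsilyloxy)benzene F11.
- Stannylation with (Me3Sn)2 and Pd(PPh3)4 (toluene, 100 °C) should give the aryltrimethylstannane F12.
- Coupling of F12 with bromide 10 (Pd(PPh3)4, CuI, DMF, 60 °C) should give 11 under neutral conditions that tolerate the free alcohol.

**Further compounds**
F1 | step 9 | 3-(benzyloxy)-6-(2-diazoacetyl)-2-[4-methoxy-3,5-bis(triisopropylsilyloxy)phenyl]-4H-pyran-4-one | [N-]=[N+]=CC(=O)c1cc(=O)c(OCc2ccccc2)c(-c2cc(O[Si](C(C)C)(C(C)C)C(C)C)c(OC)c(O[Si](C(C)C)(C(C)C)C(C)C)c2)o1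
F2 | step 9 | 2-{5-(benzyloxy)-6-[4-methoxy-3,5-bis(triisopropylsilyloxy)phenyl]-4-oxo-4H-pyran-2-yl}ethen-1-one (pyranonylketene) | O=C=Cc1cc(=O)c(OCc2ccccc2)c(-c2cc(O[Si](C(C)C)(C(C)C)C(C)C)c(OC)c(O[Si](C(C)C)(C(C)C)C(C)C)c2)o1
F3 | step 9 | 4-{5-(benzyloxy)-6-[4-methoxy-3,5-bis(triisopropylsilyloxy)phenyl]-4-oxo-4H-pyran-2-yl}-2-methyl-3-(triisopropylsilyloxy)cyclobut-2-en-1-one (racemic) | CC1=C(O[Si](C(C)C)(C(C)C)C(C)C)C(c2cc(=O)c(OCc3ccccc3)c(-c3cc(O[Si](C(C)C)(C(C)C)C(C)C)c(OC)c(O[Si](C(C)C)(C(C)C)C(C)C)c3)o2)C1=O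
F4 | step 9 | (3E)-4-{5-(benzyloxy)-6-[4-methoxy-3,5-bis(triisopropylsilyloxy)phenyl]-4-oxo-4H-pyran-2-yl}-2-methyl-3-(triisopropylsilyloxy)buta-1,3-dien-1-one | O=C=C(C)/C(O[Si](C(C)C)(C(C)C)C(C)C)=C\c1cc(=O)c(OCc2ccccc2)c(-c2cc(O[Si](C(C)C)(C(C)C)C(C)C)c(OC)c(O[Si](C(C)C)(C(C)C)C(C)C)c2)o1
F5 | step 9 | 3-(benzyloxy)-2-[4-methoxy-3,5-bis(triisopropylsilyloxy)phenyl]-6-methyl-7-(triisopropylsilyloxy)-4aH-chromene-4,5-dione (racemic) | CC1=C(O[Si](C(C)C)(C(C)C)C(C)C)C=C2OC(-c3cc(O[Si](C(C)C)(C(C)C)C(C)C)c(OC)c(O[Si](C(C)C)(C(C)C)C(C)C)c3)=C(OCc3ccccc3)C(=O)C2C1=O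
F6 | step 9 | 3-(benzyloxy)-5-hydroxy-2-[4-methoxy-3,5-bis(triisopropylsilyloxy)phenyl]-6-methyl-7-(triisopropylsilyloxy)-4H-chromen-4-one | Cc1c(O[Si](C(C)C)(C(C)C)C(C)C)cc2oc(-c3cc(O[Si](C(C)C)(C(C)C)C(C)C)c(OC)c(O[Si](C(C)C)(C(C)C)C(C)C)c3)c(OCc3ccccc3)c(=O)c2c1O
F7 | step 9 | 3-(benzyloxy)-5-hydroxy-8-iodo-2-[4-methoxy-3,5-bis(triisopropylsilyloxy)phenyl]-6-methyl-7-(triisopropylsilyloxy)-4H-chromen-4-one | Cc1c(O[Si](C(C)C)(C(C)C)C(C)C)c(I)c2oc(-c3cc(O[Si](C(C)C)(C(C)C)C(C)C)c(OC)c(O[Si](C(C)C)(C(C)C)C(C)C)c3)c(OCc3ccccc3)c(=O)c2c1O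
F8 | step 8 | 5-(benzyloxy)-N-methoxy-6-[4-methoxy-3,5-bis(triisopropylsilyloxy)phenyl]-N-methyl-4-oxo-4H-pyran-2-carboxamide | CON(C)C(=O)c1cc(=O)c(OCc2ccccc2)c(-c2cc(O[Si](C(C)C)(C(C)C)C(C)C)c(OC)c(O[Si](C(C)C)(C(C)C)C(C)C)c2)o1
F9 | step 8 | 5-(benzyloxy)-6-[4-methoxy-3,5-bis(triisopropylsilyloxy)phenyl]-2-propanoyl-4H-pyran-4-one | CCC(=O)c1cc(=O)c(OCc2ccccc2)c(-c2cc(O[Si](C(C)C)(C(C)C)C(C)C)c(OC)c(O[Si](C(C)C)(C(C)C)C(C)C)c2)o1
F10 | step 8 | 1-{5-(benzyloxy)-6-[4-methoxy-3,5-bis(triisopropylsilyloxy)phenyl]-4-oxo-4H-pyran-2-yl}-4,4,4-trifluoro-2-methylbutane-1,3-dione (racemic) | CC(C(=O)C(F)(F)F)C(=O)c1cc(=O)c(OCc2ccccc2)c(-c2cc(O[Si](C(C)C)(C(C)C)C(C)C)c(OC)c(O[Si](C(C)C)(C(C)C)C(C)C)c2)o1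
F11 | step 6 | 5-iodo-2-methoxy-1,3-bis(triisopropylsilyloxy)benzene | COc1c(O[Si](C(C)C)(C(C)C)C(C)C)cc(I)cc1O[Si](C(C)C)(C(C)C)C(C)C
F12 | step 6 | [4-methoxy-3,5-bis(triisopropylsilyloxy)phenyl]trimethylstannane | COc1c(O[Si](C(C)C)(C(C)C)C(C)C)cc([Sn](C)(C)C)cc1O[Si](C(C)C)(C(C)C)C(C)C
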